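**Retrosynthetic overview**
1. Lower unit: the pyran ring is bought intact in flat, achiral kaempferol 1 and taken down the anthocyanidin branch, 1 → pelargonidin chloride 2 → flavan-3-one 3 (in the flask) → (−)-epiafzelechin 4; C2 and C3 are set together (cis) in the reductase-type step.
2. Upper unit: achiral isoliquiritigenin 5 closes its pyran ring (ring C) by a chalcone-isomerase-type asymmetric oxa-Michael addition to (2S)-liquiritigenin 6 (sets C2); this is the only ring made in the route.
3. Union (last bond): 6 → flavan-4-ol 7 → quinone methide 8, trapped at C8 of 4 anti to the 2-aryl group → target 9 (sets C4).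
4. Disconnections in retrosynthetic order: C4–C8 interflavan bond; C4–O of the upper unit; O1–C2 of the upper pyran ring; the C–H bonds at C2/C3 and the C4 oxygen of the lower pyran ring.
5. No protecting groups; all four stereocentres arise from two achiral flavonoids.

Assumption: kaempferol and isoliquiritigenin are bought as bulk plant flavonoids; the facial sense of the two chiral catalysts (steps 2 and 3) is assigned from transition-state models and is checked on the first run (CD and optical rotation against the natural monomers), the mirror-image or pseudo-enantiomeric catalyst being equally available.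

**Route**

Step 1
Reactants: 1 kaempferol
Product: 2 pelargonidin chloride
Conditions: Zn(Hg), 3% HCl in MeOH, 20 °C, 15 min
Reagents that add atoms: hydrogen chloride, Cl
Why: Zinc in acid transfers two electrons to the O-protonated flavonol (Clemmensen-type dissolving-metal reduction at C4) and the C4 oxygen then leaves as water to give the aromatic flavylium salt, the classical flavonol-to-anthocyanidin conversion; it is low-yielding (about 25%, over-reduction competes) but starts from a cheap flavonol, and no stereocentre is involved.

Step 2
Reactants: 2 pelargonidin chloride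
Product: 4 (−)-epiafzelechin, via flavan-3-one 3 (not isolated)
Conditions: RuCl[(R,R)-TsDPEN](p-cymene) (2 mol%), HCO2H/Et3N (5:2), degassed DMF, 25 °C, Ar
Reagents that add atoms: none
Why: Proposed new method: the flavylium cation, a stronger hydride acceptor than the pyridinium and quinolinium salts that this Ru–H/formate system already reduces, takes a first hydride (at C2 or C4) to give an enol that tautomerises to 3, whose C2–H (α to C=O, benzylic, α to O) epimerises fast in HCO2H/Et3N, so the second, Noyori–Ikariya-type hydride delivery to C3 runs as a dynamic kinetic resolution, anti to the 2-aryl group (hence cis) and on the C3 Si face selected by the (R,R) ligand (aryloxy-bearing C2 side next to the η6-arene), setting C2 and C3 together as 2R,3R; closest known reactions are asymmetric transfer hydrogenation with dynamic kinetic resolution of α-aryl cyclic ketones and the catalytic hydrogenation of anthocyanidin chlorides to racemic cis-flavan-3-ols.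

Step 3
Reactants: 5 isoliquiritigenin
Product: 6 (2S)-liquiritigenin
Conditions: 9-amino(9-deoxy)epi-quinidine 3,5-bis(CF3)C6H3-thiourea (15 mol%), EtOAc/toluene 1:2, 25 °C, 48 h; recrystallise
Reagents that add atoms: none
Why: Proposed new method: the quinuclidine base beside a thiourea oxyanion hole copies the chalcone isomerase active site, deprotonating the 2'-OH while hydrogen-bonding the carbonyl/enolate oxygen, so the 6-endo oxa-Michael addition closes ring C on one enantiotopic face of the enone and sets C2 as S under kinetic control (stopped near 85% conversion because the catalyst also reopens the product; ee raised by recrystallisation); closest known reactions are the cinchona-thiourea cyclisation of activated 2'-hydroxychalcone β-keto esters (high ee) and the cinchona-base cyclisation of plain 2'-hydroxychalcones (moderate ee).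

Step 4
Reactants: 6 (2S)-liquiritigenin; 4 (−)-epiafzelechin
Product: 9 cassiaflavan-(4β→8)-epiafzelechin, via flavan-4-ol 7 (not isolated), via quinone methide 8 (not isolated)
Conditions: NaBH4, EtOH, 0 °C, N2; then added to 4 (3 equiv) in 0.1 M aq HCl, 25 °C, 3 h
Reagents that add atoms: none
Why: NaBH4 reduces the ketone without touching C2, acid ionises 7 to the 7-OH-stabilised quinone methide 8 (as its O-protonated benzylic cation), and the most nucleophilic carbon of 4 (C8 of the phloroglucinol ring) adds in a Friedel–Crafts alkylation along the axial trajectory anti to the equatorial 2-aryl group, setting C4 as R (2,4-trans, 4β) exactly as in the presumed flavan-4-ol condensation of the biosynthesis; the minor 4α epimer and C6-linked regioisomer are removed on Sephadex LH-20 and by reverse-phase HPLC, and excess 4 is recovered.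

**Compound list**
1 | kaempferol, 3,5,7-trihydroxy-2-(4-hydroxyphenyl)-4H-chromen-4-one | O=c1c(O)c(-c2ccc(O)cc2)oc2cc(O)cc(O)c12 | starting material
2 | pelargonidin chloride, 3,5,7-trihydroxy-2-(4-hydroxyphenyl)chromenylium chloride | Oc1ccc(cc1)-c1[o+]c2cc(O)cc(O)c2cc1O.[Cl-] | intermediate
3 | 5,7-dihydroxy-2-(4-hydroxyphenyl)chroman-3-one (flavan-3-one; C2 labile, epimers interconvert) | O=C1Cc2c(O)cc(O)cc2OC1c1ccc(O)cc1 | intermediate
4 | (−)-epiafzelechin, (2R,3R)-2-(4-hydroxyphenyl)chromane-3,5,7-triol (2,3-cis) | O[C@@H]1Cc2c(O)cc(O)cc2O[C@@H]1c1ccc(O)cc1 | intermediate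
5 | isoliquiritigenin, (E)-1-(2,4-dihydroxyphenyl)-3-(4-hydroxyphenyl)prop-2-en-1-one | O=C(/C=C/c1ccc(O)cc1)c1ccc(O)cc1O | starting material
6 | (2S)-liquiritigenin, (2S)-7-hydroxy-2-(4-hydroxyphenyl)chroman-4-one | O=C1C[C@@H](c2ccc(O)cc2)Oc2cc(O)ccc12 | intermediate
7 | (2S,4S)-2-(4-hydroxyphenyl)chromane-4,7-diol (2,4-cis flavan-4-ol) | O[C@H]1C[C@@H](c2ccc(O)cc2)Oc2cc(O)ccc12 | intermediate
8 | (2S)-2-(4-hydroxyphenyl)-2,3-dihydro-7H-chromen-7-one (para-quinone methide) | O=C1C=CC2=CC[C@@H](c3ccc(O)cc3)OC2=C1 | intermediate
9 | (2R,3R)-8-[(2S,4R)-7-hydroxy-2-(4-hydroxyphenyl)chroman-4-yl]-2-(4-hydroxyphenyl)chromane-3,5,7-triol (upper unit 2,4-trans, lower unit 2,3-cis) | Oc1ccc([C@@H]2C[C@@H](c3c(O)cc(O)c4c3O[C@H](c3ccc(O)cc3)[C@H](O)C4)c3ccc(O)cc3O2)cc1 | target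

**Totals**
Total step count: 4.
Longest linear sequence: 3 steps (1 → 2 → 4 → 9; steps 1, 2 and 4).

**Steps most likely to fail, each with a fallback**

Step 3 (asymmetric ring closure of an unprotected, electron-rich chalcone; low rate, modest ee or erosion by ring reopening). The fallback sets out from 5 and gives up asymmetric ring closure. The ring is closed under thermodynamic control (NaOAc, EtOH/H2O, reflux) to racemic liquiritigenin F2. F2 is then resolved kinetically by transfer hydrogenation with RuCl[(R,R)-TsDPEN](p-cymene) (1 mol%) and HCO2Na in H2O/EtOAc at 40 °C to about 55% conversion. By the aryl-ketone rule this catalyst reduces only the (2R) enantiomer, to (2R,4R)-2-(4-hydroxyphenyl)chromane-4,7-diol F3, which is removed by chromatography. The unreacted ketone is (2S)-liquiritigenin, so the route is rejoined at 6 (at most 50% yield, high ee).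

Step 2 (two hydride transfers and a dynamic kinetic resolution on an unprotected anthocyanidin; pigment degradation or low ee/dr). The fallback sets out from 2 and gives up asymmetric catalysis. 2 is hydrogenated over PtO2 (H2, 3 bar, EtOH), the classical cis-selective reduction of anthocyanidin chlorides, to racemic epiafzelechin F1. F1 is resolved by preparative chromatography on a cellulose tris(3,5-dimethylphenylcarbamate) phase; the (2R,3R) enantiomer is 4, where the route is rejoined.

Step 4 (self-condensation of the labile flavan-4-ol, or poor 4β/4α and C8/C6 selectivity in aqueous acid). The fallback sets out from 6 and replaces the fleeting electrophile by a storable one. 6 is reduced as before (NaBH4, EtOH, 0 °C) to 7, and the cation is trapped with benzyl mercaptan (BnSH, AcOH, EtOH, 25 °C) to (2S,4R)-4-(benzylsulfanyl)-2-(4-hydroxyphenyl)chroman-7-ol F4, which can be purified as the single 2,4-trans isomer. F4 is then activated by the thiophilic Lewis acid AgBF4 in THF at 0 °C in the presence of 4 (3 equiv); the same C4 cation is released slowly under non-aqueous conditions and the route is rejoined at 9.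

**Further compounds**
F1 | step 2 | racemic epiafzelechin, rac-(2R,3R)-2-(4-hydroxyphenyl)chromane-3,5,7-triol | O[C@@H]1Cc2c(O)cc(O)cc2O[C@@H]1c1ccc(O)cc1.O[C@H]1Cc2c(O)cc(O)cc2O[C@H]1c1ccc(O)cc1
F2 | step 3 | racemic liquiritigenin, 7-hydroxy-2-(4-hydroxyphenyl)chroman-4-one (racemate) | O=C1CC(c2ccc(O)cc2)Oc2cc(O)ccc12
F3 | step 3 | (2R,4R)-2-(4-hydroxyphenyl)chromane-4,7-diol | O[C@@H]1C[C@H](c2ccc(O)cc2)Oc2cc(O)ccc12
F4 | step 4 | (2S,4R)-4-(benzylsulfanyl)-2-(4-hydroxyphenyl)chroman-7-ol | c1ccccc1CS[C@@H]1C[C@@H](c2ccc(O)cc2)Oc2cc(O)ccc12
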